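## Retrosynthetic overview

1. The dihydropyran is made last by acid-catalysed cyclodehydration of a δ-hydroxy ketone. Its 3-oxopentyl arm comes from a Horner–Wadsworth–Emmons reaction and its CH2OH from a formaldehyde aldol on an aldehyde grown from the bridge ketone; this aldol sets the spiro carbon.
2. Ring F and its two CH stereocentres come from an intramolecular ester–ketone aldol condensation to a dienoate, then face-selective hydrogenation. Ring E (cyclopentenone) comes from carbonylative Stille coupling and Nazarov cyclisation on the ring-D enol triflate.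
3. Key disconnection: the 8-azabicyclo[4.3.1]decane-2,10-dione core is formed by an intermolecular double Mannich reaction (primary amine + 2 CH2O) on the Michael adduct of cycloheptane-1,3-dione and methyl acrylate. These C–C bonds create the quaternary bridgehead and the piperidine.
4. Absolute configuration: (S)-1-phenylethylamine serves as the Mannich amine, the two diastereomers are separated, and the N-substituent is later exchanged for methyl.
5. Ring order: ring D (bought) → piperidine → cyclopentenone E → cyclopentene F → dihydropyran.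

Assumption: 1 is bought as a catalogue compound, the configuration of 7 is assigned by X-ray after separation, and locants C-1 to C-10 in later names refer to the 8-azabicyclo[4.3.1]decane core (C-1 quaternary bridgehead, C-2 to C-5 four-carbon bridge, C-6 bridgehead CH, C-7/N-8/C-9 aza bridge, C-10 one-carbon bridge).

## Route

Step 1
Reactants: 1 cycloheptane-1,3-dione; 2 methyl acrylate
Product: 3 methyl 3-(2,7-dioxocycloheptyl)propanoate
Conditions: Et3N (0.3 equiv), MeOH, 50 °C, slow addition of 2 (0.95 equiv)
Reagents that add atoms: none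
Why: Base-catalysed Michael addition of the doubly activated C-2 of the 1,3-dione to the acrylate, with slow addition of the acceptor to limit bis-alkylation; no stereocentre is formed.

Step 2
Reactants: 3 methyl 3-(2,7-dioxocycloheptyl)propanoate; 4 (S)-1-phenylethylamine; 5 formaldehyde (as paraformaldehyde, 2.2 equiv)
Product: 7 methyl 3-{(1R,6R)-2,10-dioxo-8-[(1S)-1-phenylethyl]-8-azabicyclo[4.3.1]decan-1-yl}propanoate, via mono-Mannich amine 6 (not isolated)
Conditions: 4, (CH2O)n, MeOH, 50 °C, 1 h (bis-aminal pre-formed, which keeps free amine away from the dione); then 3, AcOH (2 equiv), 65 °C; chromatography removes the (1S,6S) diastereomer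
Reagents that add atoms: none
Why: Double Mannich piperidone annulation in which the first iminium is attacked by the enolised dione C-2 (giving 6) and the second closes onto one of the two enantiotopic α'-CH2 groups, so the two bridgeheads are necessarily cis-bridged and the (S)-auxiliary turns the two ring-closure modes into separable diastereomers, of which the (1R,6R) isomer is kept.

Step 3
Reactants: 7 methyl 3-{(1R,6R)-2,10-dioxo-8-[(1S)-1-phenylethyl]-8-azabicyclo[4.3.1]decan-1-yl}propanoate
Product: 8 methyl 3-{(1R,6R)-10-oxo-8-[(1S)-1-phenylethyl]-2-(trifluoromethanesulfonyloxy)-8-azabicyclo[4.3.1]dec-2-en-1-yl}propanoate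
Conditions: KN(SiMe3)2 (1.1 equiv), THF, −78 °C; PhNTf2, −78 → 0 °C
Reagents that add atoms: N-phenylbis(trifluoromethanesulfonimide), O=S(=O)(N(c1ccccc1)S(=O)(=O)C(F)(F)F)C(F)(F)F
Why: Kinetic enolate O-triflation, which gives a single enol triflate because the C-2 ketone can enolise only towards C-3 (C-1 is quaternary and the C-10 ketone lies between C-1 and the bridgehead CH); no stereocentre changes.

Step 4
Reactants: 8 the enol triflate; 9 tributyl(vinyl)stannane
Product: 10 methyl 3-{(1S,6R)-2-acryloyl-10-oxo-8-[(1S)-1-phenylethyl]-8-azabicyclo[4.3.1]dec-2-en-1-yl}propanoate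
Conditions: Pd(PPh3)4 (5 mol %), LiCl (3 equiv), CO (1 atm), THF, 55 °C
Reagents that add atoms: carbon monoxide, [C-]#[O+]
Why: Carbonylative Stille coupling (oxidative addition of zerovalent palladium to the vinyl triflate, CO insertion, vinyl transfer from tin) gives the divinyl ketone; the descriptor at C-1 changes only through priority rules and no stereocentre is touched.

Step 5
Reactants: 10 the divinyl ketone
Product: 11 N-(1-phenylethyl) tricyclic enone (cyclopent-2-enone ring E fused at C-2/C-3 with its C=O on C-2; C-10 ketone and ester arm kept)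
Conditions: MeSO3H (5 equiv), CH2Cl2, 0 °C → rt
Reagents that add atoms: none
Why: Nazarov cyclisation, in which acid-promoted conrotatory 4π-electrocyclisation joins C-3 to the vinyl terminus and proton loss gives the thermodynamically preferred tetrasubstituted C-2=C-3 enone, so the transient stereocentre is erased.

Step 6
Reactants: 11 N-(1-phenylethyl) tricyclic enone
Product: 13 N-H tricyclic enone (11 without the phenylethyl group), via 1-chloroethyl carbamate 12 (not isolated)
Conditions: ClCO2CH(Cl)CH3 (1.5 equiv), ClCH2CH2Cl, 0 → 80 °C; evaporate; MeOH, 65 °C; aq. NaHCO3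
Reagents that add atoms: 1-chloroethyl chloroformate, CC(Cl)OC(Cl)=O (its atoms stay only in 12)
Why: Olofson N-dealkylation (von Braun-type), in which chloride cleaves the acylammonium ion at the benzylic carbon because both ring N-CH2 groups are far less reactive (one is neopentyl) and methanolysis of the carbamate frees the secondary amine; ring stereocentres are untouched.

Step 7
Reactants: 13 N-H tricyclic enone; 5 formaldehyde (37 % aq.)
Product: 14 N-methyl tricyclic enone
Conditions: NaBH(OAc)3 (1.5 equiv), AcOH (cat.), ClCH2CH2Cl, 0 °C → rt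
Reagents that add atoms: none
Why: Reductive amination via the iminium ion, with a hydride source that leaves the hindered ketone and the tetrasubstituted enone alone; no stereocentre is formed.

Step 8
Reactants: 14 N-methyl tricyclic enone
Product: 15 tetracyclic dienoate keto ester (ring F closed; methyl ester on the new ring-F alkene carbon; C-10 ketone)
Conditions: NaOMe (1.5 equiv), MeOH, 65 °C
Reagents that add atoms: none
Why: Intramolecular aldol condensation, in which the ester enolate attacks the ring-E carbonyl in a 5-exo mode (the competing conjugate addition would be 5-endo) and E1cB dehydration gives the conjugated dienoate; no stereocentre is formed.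

Step 9
Reactants: 15 tetracyclic dienoate keto ester
Product: 16 C-10 spiro-oxirane of 15 (both epimers)
Conditions: Me3S+ I− (3 equiv), KN(SiMe3)2 (2.8 equiv), THF, −10 °C; then 15, 0 °C → rt
Reagents that add atoms: trimethylsulfonium iodide, C[S+](C)C.[I-]
Why: Corey–Chaykovsky epoxidation, in which the small sulfonium ylide adds irreversibly to the non-enolisable bridge ketone; the epoxide configuration does not matter because it is erased in steps 10 and 11.

Step 10
Reactants: 16 C-10 spiro-oxirane
Product: 17 C-10 carbaldehyde (C-10 H; both epimers)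
Conditions: BF3·OEt2 (2.5 equiv), CH2Cl2, −78 → −20 °C; aq. NaHCO3
Reagents that add atoms: none
Why: Meinwald rearrangement (Lewis-acid opening at the tertiary carbon, then 1,2-hydride shift), with elimination blocked because the neighbours are a quaternary carbon and a bridgehead; the C-10 epimers converge in step 11.

Step 11
Reactants: 17 C-10 carbaldehyde; 5 formaldehyde (37 % aq.)
Product: 18 C-10 hydroxymethyl carbaldehyde (CH2OH syn to the C-2–C-5 bridge; CHO syn to the aza bridge)
Conditions: K2CO3 (0.5 equiv), MeOH, 0 °C → rt; formalin added slowly in slight excess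
Reagents that add atoms: none
Why: Crossed aldol addition (hydroxymethylation) in which one molecule of formaldehyde adds to the exocyclic enolate on the face over the unsaturated four-carbon bridge (one flanking axial H against two on the piperidine side) with nothing lost, retro-aldol equilibration favours the same isomer since the larger CH2OH group sits on the less crowded side, and the mild carbonate base with only a slight excess of formaldehyde avoids crossed Cannizzaro reduction of the product aldehyde; this sets C-10.

Step 12
Reactants: 18 C-10 hydroxymethyl carbaldehyde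
Product: 19 tert-butyldimethylsilyl ether of 18
Conditions: TBSCl, imidazole, DMF, rt
Reagents that add atoms: tert-butyldimethylsilyl chloride, CC(C)(C)[Si](C)(C)Cl
Why: Silylation of the primary alcohol, which stops retro-aldol loss of formaldehyde and removes a hydroxyl that would direct the later hydrogenation to the wrong face.

Step 13
Reactants: 19 the silyl ether aldehyde; 20 diethyl (2-oxobutyl)phosphonate
Product: 21 (E)-enone (C-10 bears CH=CH–C(=O)Et and CH2OTBS)
Conditions: NaH (1.4 equiv), 20 (1.5 equiv), THF, 0 °C; then 19, 0 → 50 °C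
Reagents that add atoms: none
Why: Horner–Wadsworth–Emmons olefination of the non-enolisable aldehyde with the stabilised β-ketophosphonate anion gives the (E)-enone; no stereocentre is affected.

Step 14
Reactants: 21 (E)-enone
Product: 22 saturated keto ester (C-10 bears CH2CH2C(=O)Et and CH2OTBS; ring-fusion H and ester α-H cis on the C-9 face)
Conditions: H2 (50 bar), [Ir(cod)(PCy3)(py)]PF6 (10 mol %), CH2Cl2, rt (21 as its CF3CO2H salt; NaHCO3 work-up)
Reagents that add atoms: none
Why: Homogeneous catalytic hydrogenation adds H2 syn to the side-chain enone alkene and to the ester-conjugated ring-F alkene from the face opposite the silyloxymethyl-bearing C-10, which sets the ring-fusion CH and the ester CH cis to each other and to the C-1–C-9 bond, while the shielded tetrasubstituted C-2=C-3 alkene is left.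

Step 15
Reactants: 22 saturated keto ester
Product: 23 δ-hydroxy ketone (22 without the silyl group)
Conditions: HF·pyridine, THF, 0 °C → rt
Reagents that add atoms: none
Why: Fluoride-mediated desilylation under conditions too mild to epimerise the ester α-carbon.

Step 16
Reactants: 23 δ-hydroxy ketone
Product: 25 target CNP0159589.3 (full description in the list), via cyclic hemiketal 24 (not isolated)
Conditions: camphorsulfonic acid (1.3 equiv), toluene, 4 Å molecular sieves, 60 °C; Et3N quench
Reagents that add atoms: none
Why: Acid-catalysed hemiketalisation of the δ-hydroxy ketone and dehydration to the endocyclic enol ether (the favoured isomer for a six-membered ring) gives the 6-ethyl-3,4-dihydro-2H-pyran; no stereocentre is touched.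

## Compound list

1 | cycloheptane-1,3-dione | O=C1CCCCC(=O)C1 | starting material
2 | methyl acrylate | C=CC(=O)OC | starting material
3 | methyl 3-(2,7-dioxocycloheptyl)propanoate | COC(=O)CCC1C(=O)CCCCC1=O | intermediate
4 | (S)-1-phenylethylamine | C[C@H](N)c1ccccc1 | starting material
5 | formaldehyde (paraformaldehyde or formalin) | C=O | starting material
6 | methyl 3-[2,7-dioxo-1-({[(1S)-1-phenylethyl]amino}methyl)cycloheptyl]propanoate | COC(=O)CCC1(CN[C@@H](C)c2ccccc2)C(=O)CCCCC1=O | intermediate
7 | methyl 3-{(1R,6R)-2,10-dioxo-8-[(1S)-1-phenylethyl]-8-azabicyclo[4.3.1]decan-1-yl}propanoate | O=C2[C@@H]1CCCC(=O)[C@@]2(CCC(=O)OC)CN([C@@H](C)c3ccccc3)C1 | intermediate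
8 | methyl 3-{(1R,6R)-10-oxo-8-[(1S)-1-phenylethyl]-2-(trifluoromethanesulfonyloxy)-8-azabicyclo[4.3.1]dec-2-en-1-yl}propanoate | O=C2[C@@H]1CCC=C(OS(=O)(=O)C(F)(F)F)[C@@]2(CCC(=O)OC)CN([C@@H](C)c3ccccc3)C1 | intermediate
9 | tributyl(vinyl)stannane | C=C[Sn](CCCC)(CCCC)CCCC | starting material
10 | methyl 3-{(1S,6R)-2-acryloyl-10-oxo-8-[(1S)-1-phenylethyl]-8-azabicyclo[4.3.1]dec-2-en-1-yl}propanoate | O=C2[C@@H]1CCC=C(C(=O)C=C)[C@@]2(CCC(=O)OC)CN([C@@H](C)c3ccccc3)C1 | intermediate
11 | N-[(1S)-1-phenylethyl] tricyclic enone: cyclopent-2-enone (ring E) fused at C-2/C-3, C=O on C-2, C-10 ketone, methyl propanoate arm on C-1, bridgeheads as in 7 | O=C2[C@@H]1CCC3=C(C(=O)CC3)[C@@]2(CCC(=O)OC)CN([C@@H](C)c4ccccc4)C1 | intermediate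
12 | 1-chloroethyl carbamate of 13 (N-8 bears CO2CH(Cl)CH3) | O=C2[C@@H]1CCC3=C(C(=O)CC3)[C@@]2(CCC(=O)OC)CN(C(=O)OC(C)Cl)C1 | intermediate
13 | N-H tricyclic enone (11 without the phenylethyl group) | O=C2[C@@H]1CCC3=C(C(=O)CC3)[C@@]2(CCC(=O)OC)CNC1 | intermediate
14 | N-methyl tricyclic enone | O=C2[C@@H]1CCC3=C(C(=O)CC3)[C@@]2(CCC(=O)OC)CN(C)C1 | intermediate
15 | tetracyclic dienoate keto ester: ring F closed between the ester α-carbon and the former ring-E carbonyl carbon, diene C-3=C-2–C=C(CO2Me), C-10 ketone, N-methyl, bridgeheads as in 7 | O=C2[C@@H]1CCC3=C4C(CC3)=C(C(=O)OC)C[C@@]42CN(C)C1 | intermediate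
16 | C-10 spiro-oxirane of 15 (both C-10 epimers) | O1CC12[C@@H]3CCC4=C5C(CC4)=C(C(=O)OC)C[C@@]52CN(C)C3 | intermediate
17 | C-10 carbaldehyde (C-10 H, both epimers) | O=CC2[C@@H]1CCC3=C4C(CC3)=C(C(=O)OC)C[C@@]42CN(C)C1 | intermediate
18 | C-10 hydroxymethyl carbaldehyde: CH2OH syn to the C-2–C-5 bridge, CHO syn to the aza bridge | O=C[C@@]2(CO)[C@@H]1CCC3=C4C(CC3)=C(C(=O)OC)C[C@@]42CN(C)C1 | intermediate
19 | tert-butyldimethylsilyl ether of 18 | O=C[C@@]2(CO[Si](C)(C)C(C)(C)C)[C@@H]1CCC3=C4C(CC3)=C(C(=O)OC)C[C@@]42CN(C)C1 | intermediate
20 | diethyl (2-oxobutyl)phosphonate | CCC(=O)CP(=O)(OCC)OCC | starting material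
21 | (E)-enone: C-10 bears (E)-CH=CH–C(=O)Et and CH2OTBS | CCC(=O)/C=C/[C@@]2(CO[Si](C)(C)C(C)(C)C)[C@@H]1CCC3=C4C(CC3)=C(C(=O)OC)C[C@@]42CN(C)C1 | intermediate
22 | saturated keto ester: C-10 bears CH2CH2C(=O)Et and CH2OTBS; ring-fusion H and ester α-H cis, on the face of the C-1–C-9 bond | CCC(=O)CC[C@@]2(CO[Si](C)(C)C(C)(C)C)[C@@H]1CCC3=C4[C@H](CC3)[C@H](C(=O)OC)C[C@@]42CN(C)C1 | intermediate
23 | δ-hydroxy ketone (22 without the silyl group) | CCC(=O)CC[C@@]2(CO)[C@@H]1CCC3=C4[C@H](CC3)[C@H](C(=O)OC)C[C@@]42CN(C)C1 | intermediate
24 | cyclic hemiketal (2-ethyl-2-hydroxytetrahydropyran spiro-fused at C-10; both anomers) | CCC1(O)CC[C@@]2(CO1)[C@@H]1CCC3=C4[C@H](CC3)[C@H](C(=O)OC)C[C@@]42CN(C)C1 | intermediate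
25 | CNP0159589.3: spiro 6-ethyl-3,4-dihydro-2H-pyran at C-10, N-methyl piperidine, C-2=C-3 alkene shared by rings D and E, methyl ester on ring F | CCC1=CC[C@@]2(CO1)[C@@H]1CCC3=C4[C@H](CC3)[C@H](C(=O)OC)C[C@@]42CN(C)C1 | target

## Summary and risks

Total step count: 16. Longest linear sequence: 16 steps (1 → 25); all other inputs are bought.

**Step 5 (Nazarov cyclisation).** The vinyl ketone is unactivated and may polymerise or give the wrong enone isomer in the presence of the protonated amine. The fallback sets out from 7 and comes back at 11. The only enolisable ketone of 7 is silylated (Me3SiOTf, Et3N) to the trimethylsilyl enol ether F1. Mukaiyama–Michael addition to acrolein (BF3·OEt2, CH2Cl2, −78 °C) gives the keto aldehyde F2, which carries a 3-oxopropyl group on C-3. A thiazolium-derived carbene (3-benzyl-5-(2-hydroxyethyl)-4-methylthiazolium chloride, Et3N, 70 °C) closes ring E by intramolecular crossed benzoin addition of the aldehyde carbon to the C-2 ketone, giving the acyloin F3. Burgess dehydration, for which the only β-hydrogen is on C-3, gives 11.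

**Step 9 (methylene transfer to the hindered bridge ketone, with the rearrangement of step 10 depending on it).** The ketone lies between a quaternary carbon and a bridgehead, and the epoxide could rearrange by ring-bond migration. The fallback sets out from 15 and comes back at 17. Lombardo methylenation (Zn, CH2Br2, TiCl4; ketone-selective and non-basic) gives the 10-methylidene compound F4. Hydroboration with 9-borabicyclo[3.3.1]nonane places boron on the terminal carbon to give the alkylborane F5. Oxidation with NaBO3 gives the primary alcohol F6, and Dess–Martin oxidation gives aldehyde 17.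

**Step 14 (hydrogenation).** The ester-conjugated alkene is tetrasubstituted and part of a diene, so chemoselectivity and face selectivity are both uncertain. The fallback sets out from 21 and comes back at 22. The side-chain enone is first reduced by conjugate hydride addition with [(Ph3P)CuH]6 in wet benzene to the keto dienoate F7. The ester-conjugated ring-F double bond is then reduced by electron transfer (Mg turnings, MeOH, rt), with protonation of both carbons from the open face, to give 22.

## Further compounds

F1 | step 5 | trimethylsilyl enol ether of 7 (OSiMe3 on C-2, C-2=C-3) | O=C2[C@@H]1CCC=C(O[Si](C)(C)C)[C@@]2(CCC(=O)OC)CN([C@@H](C)c3ccccc3)C1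
F2 | step 5 | keto aldehyde: 7 with a 3-oxopropyl group on C-3 (both C-3 epimers) | O=C2[C@@H]1CCC(CCC=O)C(=O)[C@@]2(CCC(=O)OC)CN([C@@H](C)c3ccccc3)C1
F3 | step 5 | acyloin: 2-hydroxycyclopentanone ring E fused at C-2/C-3 with OH on C-2 (ring-fusion isomers) | O=C2[C@@H]1CCC3CCC(=O)C3(O)[C@@]2(CCC(=O)OC)CN([C@@H](C)c4ccccc4)C1
F4 | step 9 | 10-methylidene analogue of 15 | C=C2[C@@H]1CCC3=C4C(CC3)=C(C(=O)OC)C[C@@]42CN(C)C1
F5 | step 9 | alkylborane: C-10 CH2–B(9-borabicyclo[3.3.1]nonan-9-yl), C-10 H | C(B5C6CCCC5CCC6)C2[C@@H]1CCC3=C4C(CC3)=C(C(=O)OC)C[C@@]42CN(C)C1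
F6 | step 9 | primary alcohol: C-10 CH2OH, C-10 H | OCC2[C@@H]1CCC3=C4C(CC3)=C(C(=O)OC)C[C@@]42CN(C)C1
F7 | step 14 | keto dienoate: 21 with the side-chain C=C reduced | CCC(=O)CC[C@@]2(CO[Si](C)(C)C(C)(C)C)[C@@H]1CCC3=C4C(CC3)=C(C(=O)OC)C[C@@]42CN(C)C1
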